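## Retrosynthetic overview

1. The C14 hydroperoxide is made last, by SN2 inversion of a (14R)-allylic mesylate with a monoperoxyketal anion, followed by one global acidic deprotection.
2. The key disconnection is C13–C14: a ligand-controlled Ni/Cr alkenylation joins alkenyl triflate 11 (decalin half) to aldehyde 18 (butenolide half). The enabling feature is the acyclic 2-methylene-carbinol unit C16H2=C13–C14(O) between the decalin (rings A/B) and the furanone ring: C13 can be an alkenyl-metal carbon made from a methyl ketone, and C14 an aldehyde carbon β to the butenolide γ-oxygen.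
3. The decalin half comes from (+)-larixol, which supplies rings A/B with C5, C6 (6α-OH), C9 and C10. It needs side-chain degradation, 8α-OH via an 8α,17-oxirane and hydride, and C18 oxidation by a 1,5-hydrogen shift from the peri 4α-methyl to the 6α-alkoxyl radical.
4. The butenolide half comes from asymmetric propiolate addition to a C3 aldehyde, then syn-carbocupration and lactonisation.
5. Ring order: A/B (from larixol) → temporary oxirane (step 2) → temporary oxolane, then γ-lactone C18–O–C6 (steps 3–5, opened in step 6) → furanone ring (step 10). No ring is formed in or after the key step.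

Key step: step 13

Assumption: (+)-larixol is taken as a purchasable chiral-pool diterpene. Labdane numbering is used throughout (C16 = carbon on C13 that becomes the exocyclic methylene, C17 = methyl on C8, C18 = 4α carbon, C19 = 4β-methyl, C20 = methyl on C10; C14 and C15 lead to the butenolide γ-carbon).

## Route

Step 1
Reactants: 1 (+)-larixol
Product: 2 6α-hydroxy-14,15-dinorlabd-8(17)-en-13-one
Conditions: KMnO4, acetone–H2O, 0 °C → rt
Reagents that add atoms: none
Why: Permanganate degradation of the tertiary vinyl carbinol (dihydroxylation, glycol cleavage, oxidative decarboxylation), the type of side-chain degradation used on sclareol-type labdanes; the monosubstituted C14=C15 alkene should react ahead of the hindered exocyclic C8=C17 alkene, and the C13 stereocentre is deliberately destroyed.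

Step 2
Reactants: 2 6α-hydroxy-14,15-dinorlabd-8(17)-en-13-one
Product: 3 8α,17-epoxy-6α-hydroxy-14,15-dinorlabdan-13-one
Conditions: m-CPBA, CH2Cl2, 0 °C
Reagents that add atoms: m-chloroperoxybenzoic acid, OOC(=O)c1cccc(Cl)c1
Why: Prilezhaev epoxidation from the α-face, away from the axial C20 methyl and guided by hydrogen bonding to the homoallylic 6α-OH, places the oxirane oxygen 8α and so fixes C8; the methyl ketone is inert at 0 °C.

Step 3
Reactants: 3 8α,17-epoxy-6α-hydroxy-14,15-dinorlabdan-13-one
Product: 4 6α,18:8α,17-diepoxy-14,15-dinorlabdan-13-one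
Conditions: PhI(OAc)2, I2, cyclohexane, hν (tungsten lamp), 40 °C
Reagents that add atoms: none
Why: Suárez hypoiodite reaction: the 6α-alkoxyl radical abstracts hydrogen from the peri 4α-methyl (C18, syn-pentane distance; the 4β-methyl is anti and out of reach) through a six-membered transition state, and iodination then ring closure gives the oxolane, which differentiates the gem-dimethyl group and sets C4 with the oxidised carbon α.

Step 4
Reactants: 4 6α,18:8α,17-diepoxy-14,15-dinorlabdan-13-one
Product: 5 6α,18-epoxy-14,15-dinorlabdane-8α,13-diol (C13 epimers)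
Conditions: LiAlH4, THF, 0 °C → reflux
Reagents that add atoms: none
Why: Hydride opens the spiro-oxirane by SN2 attack at the primary C17, leaving the oxygen on C8 as the tertiary 8α-alcohol with the new methyl β (C8 as set in step 2); the ketone is reduced in passing to a C13 epimer mixture that step 5 re-oxidises.

Step 5
Reactants: 5 6α,18-epoxy-14,15-dinorlabdane-8α,13-diol (C13 epimers)
Product: 6 8α-hydroxy-13-oxo-14,15-dinorlabdan-18,6α-olide
Conditions: RuCl3·xH2O (cat.), NaIO4, CCl4–MeCN–H2O, rt
Reagents that add atoms: sodium periodate (oxygen delivered through catalytic RuO4), [Na+].[O-]I(=O)(=O)=O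
Why: Ruthenium tetroxide oxidation converts the ether methylene C18 into the γ-lactone carbonyl and, in the same operation, the secondary C13 carbinol back into the methyl ketone; the tertiary 8-OH is inert and no stereocentre is touched.

Step 6
Reactants: 6 8α-hydroxy-13-oxo-14,15-dinorlabdan-18,6α-olide
Product: 8 methyl 6α,8α-dihydroxy-13-oxo-14,15-dinorlabdan-18-oate, via potassium carboxylate 7 (not isolated)
Conditions: KOH (1.0 equiv), MeOH–H2O, 50 °C; evaporate; then MeI, DMF, rt
Reagents that add atoms: potassium hydroxide, [K+].[OH-]; iodomethane, CI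
Why: Saponification opens the peri-fused γ-lactone and SN2 O-methylation of the carboxylate traps the open form as the methyl ester under non-acidic conditions in which relactonisation should not compete; C4 and C6 are untouched.

Step 7
Reactants: 8 methyl 6α,8α-dihydroxy-13-oxo-14,15-dinorlabdan-18-oate
Product: 9 methyl 13-oxo-6α,8α-bis(triethylsilyloxy)-14,15-dinorlabdan-18-oate
Conditions: TESOTf, 2,6-lutidine, CH2Cl2, −78 → −20 °C
Reagents that add atoms: triethylsilyl trifluoromethanesulfonate, CC[Si](CC)(CC)OS(=O)(=O)C(F)(F)F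
Why: Silyl triflate silylation protects both the hindered 6α-OH and the tertiary 8α-OH, which blocks 6-O→C18 lactonisation and alkoxide or hemiketal formation in the later basic steps; no stereocentre is affected.

Step 8
Reactants: 9 methyl 13-oxo-6α,8α-bis(triethylsilyloxy)-14,15-dinorlabdan-18-oate
Product: 11 methyl 6α,8α-bis(triethylsilyloxy)-13-(trifluoromethylsulfonyloxy)-14,15-dinorlabd-13(16)-en-18-oate, via lithium enolate 10 (not isolated)
Conditions: LDA, THF, −78 °C; then PhNTf2, −78 → 0 °C
Reagents that add atoms: N-phenylbis(trifluoromethanesulfonimide), O=S(=O)(N(c1ccccc1)S(=O)(=O)C(F)(F)F)C(F)(F)F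
Why: Kinetic deprotonation of the methyl ketone at the methyl group (C16) and O-sulfonylation of the less substituted enolate give the 2-triflyloxy-1-alkene; the ester on quaternary C4 has no α-hydrogen and is shielded.

Step 9
Reactants: 12 3-(tert-butyldimethylsilyloxy)propanal; 13 methyl propiolate
Product: 14 methyl (4S)-6-(tert-butyldimethylsilyloxy)-4-hydroxyhex-2-ynoate
Conditions: ProPhenol ligand (10 mol %, the antipode that delivers the 4S carbinol), Me2Zn, Ph3PO (20 mol %), toluene, 0 °C
Reagents that add atoms: none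
Why: Catalytic asymmetric alkynylation (dinuclear zinc–ProPhenol) adds the zinc acetylide of methyl propiolate to one aldehyde face and sets the carbinol centre (4S), the future butenolide γ-carbon, under ligand control.

Step 10
Reactants: 14 methyl (4S)-6-(tert-butyldimethylsilyloxy)-4-hydroxyhex-2-ynoate
Product: 16 (5S)-5-[2-(tert-butyldimethylsilyloxy)ethyl]-4-methylfuran-2(5H)-one, via (Z)-hydroxy enoate 15 (not isolated)
Conditions: Me2CuLi (from CuI and MeLi), THF, −78 °C; aq. NH4Cl, warm to rt
Reagents that add atoms: lithium dimethylcuprate, [Li+].C[Cu-]C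
Why: Syn-carbocupration of the ynoate puts methyl on the β-carbon and, after protonation, leaves ester and carbinol cis on the (Z)-enoate, so lactonisation to the β-methylbutenolide is spontaneous; the carbinol centre is not involved.

Step 11
Reactants: 16 (5S)-5-[2-(tert-butyldimethylsilyloxy)ethyl]-4-methylfuran-2(5H)-one
Product: 17 (5S)-5-(2-hydroxyethyl)-4-methylfuran-2(5H)-one
Conditions: HF·pyridine, THF, 0 °C → rt
Reagents that add atoms: none
Why: Fluoride-mediated desilylation under weakly acidic conditions frees the primary alcohol without base, so the γ-centre cannot epimerise and oxa-Michael closure onto the butenolide is not triggered.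

Step 12
Reactants: 17 (5S)-5-(2-hydroxyethyl)-4-methylfuran-2(5H)-one
Product: 18 [(2S)-3-methyl-5-oxo-2,5-dihydrofuran-2-yl]acetaldehyde
Conditions: Dess–Martin periodinane, CH2Cl2, 0 °C → rt; used at once
Reagents that add atoms: none
Why: Dess–Martin oxidation under non-basic conditions gives the β-acyloxy aldehyde without α-deprotonation and β-elimination of the lactone oxygen.

Step 13
Reactants: 11 methyl 6α,8α-bis(triethylsilyloxy)-13-(trifluoromethylsulfonyloxy)-14,15-dinorlabd-13(16)-en-18-oate; 18 [(2S)-3-methyl-5-oxo-2,5-dihydrofuran-2-yl]acetaldehyde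
Product: 19 methyl (14R)-14-hydroxy-15-[(2S)-3-methyl-5-oxo-2,5-dihydrofuran-2-yl]-6α,8α-bis(triethylsilyloxy)labd-13(16)-en-18-oate
Conditions: CrCl2 (cat.)/chiral oxazoline–sulfonamide ligand/proton sponge (ligand antipode that delivers 14R), NiCl2·2,9-dimethyl-1,10-phenanthroline (cat.), Mn, Cp2ZrCl2, LiCl, MeCN, rt
Reagents that add atoms: none
Why: Nozaki–Hiyama–Kishi alkenylation: Ni(0) inserts into the C13–OTf bond of 11, the alkenyl group passes to Cr(III), and the alkenylchromium adds to the aldehyde carbon of 18, with Cp2ZrCl2 releasing the chromium alkoxide and Mn returning Cr(III) to Cr(II). The closest known reaction type is the catalytic asymmetric Ni/Cr coupling of 2-haloalk-1-enes and alkenyl triflates with β-oxygenated aldehydes to give 2-methylene carbinols in fragment unions. No ring is closed; the step forms the C13–C14 bond, leaves the C13=C16 methylene in place (a σ-alkenyl metal cannot transpose) and creates C14. C14 is set by the sulfonamide-ligated chromium (reagent control of the aldehyde face, 14R, 1,3-syn to the butenolide oxygen), so that the inversion in step 15 delivers 14S. The step needs chemoselectivity for the aldehyde over the methyl ester and the butenolide and must not trigger β-elimination in 18: organochromium reagents are aldehyde-selective and essentially non-basic, and the ester on quaternary C4 is shielded.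

Step 14
Reactants: 19 methyl (14R)-14-hydroxy-15-[(2S)-3-methyl-5-oxo-2,5-dihydrofuran-2-yl]-6α,8α-bis(triethylsilyloxy)labd-13(16)-en-18-oate
Product: 20 methyl (14R)-14-(methylsulfonyloxy)-15-[(2S)-3-methyl-5-oxo-2,5-dihydrofuran-2-yl]-6α,8α-bis(triethylsilyloxy)labd-13(16)-en-18-oate
Conditions: Ms2O, Et3N, CH2Cl2, −40 °C; used crude
Reagents that add atoms: methanesulfonic anhydride, CS(=O)(=O)OS(C)(=O)=O
Why: Sulfonylation of the only free hydroxyl with retention at C14; the anhydride avoids chloride that could displace the allylic mesylate, and the low temperature avoids ionisation and oxa-Michael closure onto the butenolide.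

Step 15
Reactants: 20 methyl (14R)-14-(methylsulfonyloxy)-15-[(2S)-3-methyl-5-oxo-2,5-dihydrofuran-2-yl]-6α,8α-bis(triethylsilyloxy)labd-13(16)-en-18-oate
Product: 21 methyl (14S)-14-[(2-methoxypropan-2-yl)peroxy]-15-[(2S)-3-methyl-5-oxo-2,5-dihydrofuran-2-yl]-6α,8α-bis(triethylsilyloxy)labd-13(16)-en-18-oate
Conditions: 2-methoxyprop-2-yl hydroperoxide (3 equiv), KOtBu (2.5 equiv), THF–DMF, −40 → 0 °C
Reagents that add atoms: 2-methoxyprop-2-yl hydroperoxide (as its potassium salt), COC(C)(C)OO
Why: SN2 displacement of the secondary allylic sulfonate by an α-effect peroxide anion (alkylation of a monoperoxyketal, the standard way from sulfonates to hydroperoxides) inverts C14 from R to S; the weakly basic nucleophile should favour substitution over E2, and the electron-withdrawing butenolide oxygen two carbons away disfavours ionisation.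

Step 16
Reactants: 21 methyl (14S)-14-[(2-methoxypropan-2-yl)peroxy]-15-[(2S)-3-methyl-5-oxo-2,5-dihydrofuran-2-yl]-6α,8α-bis(triethylsilyloxy)labd-13(16)-en-18-oate
Product: 22 methyl (14S)-14-hydroperoxy-6α,8α-dihydroxy-15-[(2S)-3-methyl-5-oxo-2,5-dihydrofuran-2-yl]labd-13(16)-en-18-oate (CNP0324515.1)
Conditions: 48% aq. HF, MeCN, 0 °C → rt
Reagents that add atoms: none
Why: Aqueous acidic fluoride cleaves both triethylsilyl ethers and hydrolyses the acid-labile perketal to the free hydroperoxide in one operation; no bond to a stereocentre is broken.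

## Compound list

1 | (+)-larixol, (13S)-labda-8(17),14-diene-6α,13-diol | C=C[C@@](C)(O)CC[C@@H]1[C@@]2(C)CCCC(C)(C)[C@@H]2[C@@H](O)CC1=C | starting material
2 | 6α-hydroxy-14,15-dinorlabd-8(17)-en-13-one | CC(=O)CC[C@@H]1[C@@]2(C)CCCC(C)(C)[C@@H]2[C@@H](O)CC1=C | intermediate
3 | 8α,17-epoxy-6α-hydroxy-14,15-dinorlabdan-13-one | CC(=O)CC[C@@H]1[C@@]2(C)CCCC(C)(C)[C@@H]2[C@@H](O)C[C@]13CO3 | intermediate
4 | 6α,18:8α,17-diepoxy-14,15-dinorlabdan-13-one | CC(=O)CC[C@@H]1[C@@]2(C)CCC[C@@](C)(CO3)[C@@H]2[C@@H]3C[C@]14CO4 | intermediate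
5 | 6α,18-epoxy-14,15-dinorlabdane-8α,13-diol (C13 epimers) | CC(O)CC[C@@H]1[C@@]2(C)CCC[C@@](C)(CO3)[C@@H]2[C@@H]3C[C@@]1(C)O | intermediate
6 | 8α-hydroxy-13-oxo-14,15-dinorlabdan-18,6α-olide | CC(=O)CC[C@@H]1[C@@]2(C)CCC[C@@](C)(C(=O)O3)[C@@H]2[C@@H]3C[C@@]1(C)O | intermediate
7 | potassium 6α,8α-dihydroxy-13-oxo-14,15-dinorlabdan-18-oate | CC(=O)CC[C@@H]1[C@@]2(C)CCC[C@@](C)(C(=O)[O-])[C@@H]2[C@@H](O)C[C@@]1(C)O.[K+] | intermediate
8 | methyl 6α,8α-dihydroxy-13-oxo-14,15-dinorlabdan-18-oate | CC(=O)CC[C@@H]1[C@@]2(C)CCC[C@@](C)(C(=O)OC)[C@@H]2[C@@H](O)C[C@@]1(C)O | intermediate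
9 | methyl 13-oxo-6α,8α-bis(triethylsilyloxy)-14,15-dinorlabdan-18-oate | CC(=O)CC[C@@H]1[C@@]2(C)CCC[C@@](C)(C(=O)OC)[C@@H]2[C@@H](O[Si](CC)(CC)CC)C[C@@]1(C)O[Si](CC)(CC)CC | intermediate
10 | lithium 13(16)-enolate of 9 | [Li+].C=C([O-])CC[C@@H]1[C@@]2(C)CCC[C@@](C)(C(=O)OC)[C@@H]2[C@@H](O[Si](CC)(CC)CC)C[C@@]1(C)O[Si](CC)(CC)CC | intermediate
11 | methyl 6α,8α-bis(triethylsilyloxy)-13-(trifluoromethylsulfonyloxy)-14,15-dinorlabd-13(16)-en-18-oate | C=C(OS(=O)(=O)C(F)(F)F)CC[C@@H]1[C@@]2(C)CCC[C@@](C)(C(=O)OC)[C@@H]2[C@@H](O[Si](CC)(CC)CC)C[C@@]1(C)O[Si](CC)(CC)CC | intermediate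
12 | 3-(tert-butyldimethylsilyloxy)propanal | O=CCCO[Si](C)(C)C(C)(C)C | starting material
13 | methyl propiolate | C#CC(=O)OC | starting material
14 | methyl (4S)-6-(tert-butyldimethylsilyloxy)-4-hydroxyhex-2-ynoate | CC(C)(C)[Si](C)(C)OCC[C@H](O)C#CC(=O)OC | intermediate
15 | methyl (2Z,4S)-6-(tert-butyldimethylsilyloxy)-4-hydroxy-3-methylhex-2-enoate | CC(C)(C)[Si](C)(C)OCC[C@H](O)/C(C)=C\C(=O)OC | intermediate
16 | (5S)-5-[2-(tert-butyldimethylsilyloxy)ethyl]-4-methylfuran-2(5H)-one | CC(C)(C)[Si](C)(C)OCC[C@@H]1OC(=O)C=C1C | intermediate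
17 | (5S)-5-(2-hydroxyethyl)-4-methylfuran-2(5H)-one | OCC[C@@H]1OC(=O)C=C1C | intermediate
18 | [(2S)-3-methyl-5-oxo-2,5-dihydrofuran-2-yl]acetaldehyde | O=CC[C@@H]1OC(=O)C=C1C | intermediate
19 | methyl (14R)-14-hydroxy-15-[(2S)-3-methyl-5-oxo-2,5-dihydrofuran-2-yl]-6α,8α-bis(triethylsilyloxy)labd-13(16)-en-18-oate | C=C(CC[C@@H]1[C@@]2(C)CCC[C@@](C)(C(=O)OC)[C@@H]2[C@@H](O[Si](CC)(CC)CC)C[C@@]1(C)O[Si](CC)(CC)CC)[C@@H](C[C@@H]1OC(=O)C=C1C)O | intermediate
20 | (14R)-14-O-methanesulfonate of 19 | C=C(CC[C@@H]1[C@@]2(C)CCC[C@@](C)(C(=O)OC)[C@@H]2[C@@H](O[Si](CC)(CC)CC)C[C@@]1(C)O[Si](CC)(CC)CC)[C@@H](C[C@@H]1OC(=O)C=C1C)OS(C)(=O)=O | intermediate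
21 | methyl (14S)-14-[(2-methoxypropan-2-yl)peroxy]-15-[(2S)-3-methyl-5-oxo-2,5-dihydrofuran-2-yl]-6α,8α-bis(triethylsilyloxy)labd-13(16)-en-18-oate | C=C(CC[C@@H]1[C@@]2(C)CCC[C@@](C)(C(=O)OC)[C@@H]2[C@@H](O[Si](CC)(CC)CC)C[C@@]1(C)O[Si](CC)(CC)CC)[C@H](C[C@@H]1OC(=O)C=C1C)OOC(C)(C)OC | intermediate
22 | methyl (14S)-14-hydroperoxy-6α,8α-dihydroxy-15-[(2S)-3-methyl-5-oxo-2,5-dihydrofuran-2-yl]labd-13(16)-en-18-oate (CNP0324515.1) | C=C(CC[C@@H]1[C@@]2(C)CCC[C@@](C)(C(=O)OC)[C@@H]2[C@@H](O)C[C@@]1(C)O)[C@H](C[C@@H]1OC(=O)C=C1C)OO | target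

## Step count and risks

Total step count: 16. Longest linear sequence: 12 steps (steps 1–8, then 13–16, from larixol); the butenolide branch is 4 steps before the union.

Steps most likely to fail:

Step 15. The peroxide anion may attack the terminal C16 methylene (SN2′) or act as a base (E2 towards the 13(16),14-diene, or opening and epimerisation of the butenolide), so that clean inversion at C14 is lost. The fallback sets out from 19 and comes back at 22. Reductive 1,3-transposition of the allylic alcohol through its allylic diazene (2-nitrobenzenesulfonylhydrazide, PPh3, DEAD, THF, −30 °C → rt) moves the alkene into C13=C14 and turns C16 into a methyl group, giving the (13E)-alkene F1. A Schenck ene reaction (O2, tetraphenylporphyrin, hν, CH2Cl2, 0 °C) then puts the hydroperoxide on C14 and regenerates the C13=C16 methylene by abstraction from the C16 methyl on the more substituted side of the alkene. It should give the bis-silyl ether of the target F2 together with its C14 epimer F3, which are separated. F3 is returned to 19 by Ph3P reduction, and F2 is desilylated (HF·pyridine, THF) to 22. This fallback gives up control of C14 in exchange for neutral conditions, and it depends on the transposition giving the 13E geometry, which is not assured.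

Step 3. Electrophilic iodine (acetyl hypoiodite) may iodinate the enolisable methyl ketone or open the oxirane faster than the O–I bond is homolysed, so that the 1,5-hydrogen shift does not take place. The fallback sets out from 2 and comes back at 6. Nitrosation (NOCl, pyridine, −20 °C) gives the 6α-nitrite F4. Barton nitrite photolysis (hν > 300 nm, benzene, then warming in 2-propanol) gives the C18 oxime F5. Reductive hydrolysis (TiCl3, NH4OAc, aqueous dioxane) gives the 6α,18-lactol F6, and Ley–Griffith oxidation (TPAP, NMO) gives the lactone F7. Mukaiyama hydration of the C8=C17 alkene (Co(acac)2, PhSiH3, O2, THF) then reaches 6, with oxygen expected on the α-face, anti to the axial C20 methyl. No iodine, epoxide or hydride is involved.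

Step 13. Ligand control of the aldehyde face may be eroded by the β-acyloxy stereocentre (mismatched pairing), giving C14 epimers, and a slow coupling leaves the aldehyde time to lose the lactone oxygen by β-elimination. The fallback sets out from 11 and 18 and comes back at 19. The coupling is run with stoichiometric CrCl2 and catalytic NiCl2 in DMF–THF without chiral ligand, which should give 19 mixed with its C14 epimer F8. Dess–Martin oxidation of the mixture gives the α-methylene ketone F9. Corey–Bakshi–Shibata reduction (Me-CBS antipode chosen for 14R, catecholborane, toluene, −78 °C) then sets C14 by reagent control in a separate step and returns 19.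

Further compounds
F1 | step 15 | methyl (13E)-15-[(2S)-3-methyl-5-oxo-2,5-dihydrofuran-2-yl]-6α,8α-bis(triethylsilyloxy)labd-13-en-18-oate | C/C(CC[C@@H]1[C@@]2(C)CCC[C@@](C)(C(=O)OC)[C@@H]2[C@@H](O[Si](CC)(CC)CC)C[C@@]1(C)O[Si](CC)(CC)CC)=C\C[C@@H]1OC(=O)C=C1C
F2 | step 15 | 6,8-bis(triethylsilyl) ether of 22 (14S) | C=C(CC[C@@H]1[C@@]2(C)CCC[C@@](C)(C(=O)OC)[C@@H]2[C@@H](O[Si](CC)(CC)CC)C[C@@]1(C)O[Si](CC)(CC)CC)[C@H](C[C@@H]1OC(=O)C=C1C)OO
F3 | step 15 | C14 epimer (14R) of F2 | C=C(CC[C@@H]1[C@@]2(C)CCC[C@@](C)(C(=O)OC)[C@@H]2[C@@H](O[Si](CC)(CC)CC)C[C@@]1(C)O[Si](CC)(CC)CC)[C@@H](C[C@@H]1OC(=O)C=C1C)OO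
F4 | step 3 | 13-oxo-14,15-dinorlabd-8(17)-en-6α-yl nitrite | CC(=O)CC[C@@H]1[C@@]2(C)CCCC(C)(C)[C@@H]2[C@@H](ON=O)CC1=C
F5 | step 3 | 6α-hydroxy-13-oxo-14,15-dinorlabd-8(17)-en-18-al oxime | CC(=O)CC[C@@H]1[C@@]2(C)CCC[C@@](C)(C=NO)[C@@H]2[C@@H](O)CC1=C
F6 | step 3 | 6α,18-epoxy-18-hydroxy-14,15-dinorlabd-8(17)-en-13-one (lactol) | CC(=O)CC[C@@H]1[C@@]2(C)CCC[C@@](C)(C(O)O3)[C@@H]2[C@@H]3CC1=C
F7 | step 3 | 13-oxo-14,15-dinorlabd-8(17)-en-18,6α-olide | CC(=O)CC[C@@H]1[C@@]2(C)CCC[C@@](C)(C(=O)O3)[C@@H]2[C@@H]3CC1=C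
F8 | step 13 | C14 epimer (14S) of 19 | C=C(CC[C@@H]1[C@@]2(C)CCC[C@@](C)(C(=O)OC)[C@@H]2[C@@H](O[Si](CC)(CC)CC)C[C@@]1(C)O[Si](CC)(CC)CC)[C@H](C[C@@H]1OC(=O)C=C1C)O
F9 | step 13 | methyl 15-[(2S)-3-methyl-5-oxo-2,5-dihydrofuran-2-yl]-14-oxo-6α,8α-bis(triethylsilyloxy)labd-13(16)-en-18-oate | C=C(CC[C@@H]1[C@@]2(C)CCC[C@@](C)(C(=O)OC)[C@@H]2[C@@H](O[Si](CC)(CC)CC)C[C@@]1(C)O[Si](CC)(CC)CC)C(=O)C[C@@H]1OC(=O)C=C1C
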